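The route rests on disconnecting the central 1,3-oxazole at C4–C5 and O1–C2. The aldehyde carbon and oxygen of a 6-bromo-4-methoxyindole-3-carbaldehyde become oxazole C5 and O1. C4, N3 and C2, with the 5-bromopyrrole already on C2, come from an S-methyl N-(tosylmethyl)thioimidate. The hydrogen-bearing C4 is the position at which a tosyl group first acidifies the carbon and is then expelled on aromatisation. One base-mediated, metal-free operation thus closes the oxazole and joins all three heteroaromatic rings with both bromines in place. Both ring nitrogens carry SEM groups, because a free N–H would be deprotonated first and blunt either partner; they are removed together at the end.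

Key step: step 8

Remarks on the chemistry: SEM = 2-(trimethylsilyl)ethoxymethyl; tosyl = 4-methylbenzenesulfonyl. The C=N geometry of the thioimidate is labile; it is drawn E, and either isomer gives the same carbanion. 5-Bromo-1H-pyrrole-2-carboxylic acid is taken as the commercial pyrrole building block because its primary amide is reached in one mild step.

Step 1
Reactants: 1 6-bromo-4-methoxy-1H-indole
Product: 3 6-bromo-4-methoxy-1H-indole-3-carbaldehyde, via C3 iminium chloride 2 (not isolated)
Conditions: POCl3, DMF, 0 °C to 35 °C; then 2 M aq. NaOH, 0 °C to 60 °C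
Reagents that add atoms: N,N-dimethylformamide CN(C)C=O (formyl carbon); water O (carbonyl oxygen)
Why: Vilsmeier–Haack formylation, in which the chloroiminium ion attacks C3, the most nucleophilic indole position even beside the C4 methoxy group, and basic hydrolysis of iminium salt 2 releases the aldehyde without touching the aryl bromide or the methyl ether.

Step 2
Reactants: 3 6-bromo-4-methoxy-1H-indole-3-carbaldehyde
Product: 4 6-bromo-4-methoxy-1-{[2-(trimethylsilyl)ethoxy]methyl}-1H-indole-3-carbaldehyde
Conditions: NaH, DMF, 0 °C; SEMCl, 0 °C to rt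
Reagents that add atoms: 2-(trimethylsilyl)ethoxymethyl chloride C[Si](C)(C)CCOCCl
Why: N-alkylation (SN2) of the sodium indolide with SEMCl; the aldehyde has no α-hydrogen, and the resulting N,O-acetal withstands the strong base and thiolate of the key step yet leaves with fluoride.

Step 3
Reactants: 5 5-bromo-1H-pyrrole-2-carboxylic acid
Product: 7 5-bromo-1H-pyrrole-2-carboxamide, via acyl imidazolide 6 (not isolated)
Conditions: CDI, THF, rt; then 28% aq. NH3, 0 °C to rt
Reagents that add atoms: ammonia N
Why: Amide formation by carbonyldiimidazole activation, in which the acid gives acyl imidazolide 6 with loss of CO2 and ammonia displaces imidazole under conditions mild enough for the 2-bromopyrrole.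

Step 4
Reactants: 7 5-bromo-1H-pyrrole-2-carboxamide
Product: 8 5-bromo-1-{[2-(trimethylsilyl)ethoxy]methyl}-1H-pyrrole-2-carboxamide
Conditions: NaH (1.05 equiv), DMF, 0 °C; SEMCl (1.05 equiv), 0 °C
Reagents that add atoms: 2-(trimethylsilyl)ethoxymethyl chloride C[Si](C)(C)CCOCCl
Why: Chemoselective N-alkylation, since the pyrrole N–H is several pKa units more acidic than the carboxamide N–H, so one equivalent of NaH gives the pyrrolide and SEMCl alkylates it at N1.

Step 5
Reactants: 8 5-bromo-1-SEM-1H-pyrrole-2-carboxamide; 9 formaldehyde; 10 sodium p-toluenesulfinate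
Product: 12 5-bromo-N-[(4-methylbenzenesulfonyl)methyl]-1-SEM-1H-pyrrole-2-carboxamide, via N-hydroxymethyl amide 11 (not isolated)
Conditions: 37% aq. CH2O, 4-MeC6H4SO2Na, HCO2H/H2O/THF, 45 °C
Reagents that add atoms: none
Why: Three-component Mannich-type amidoalkylation (the condensation used to make N-(tosylmethyl)formamide), in which N-hydroxymethyl amide 11 ionises under acid to an N-acyliminium ion that sulfinate traps at sulfur to give the α-amido sulfone, the electron-poor N-SEM pyrrole being expected to tolerate dilute formic acid.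

Step 6
Reactants: 12 5-bromo-N-[(4-methylbenzenesulfonyl)methyl]-1-SEM-1H-pyrrole-2-carboxamide
Product: 13 5-bromo-N-[(4-methylbenzenesulfonyl)methyl]-1-SEM-1H-pyrrole-2-carbothioamide
Conditions: Lawesson's reagent (0.6 equiv), THF, 60 °C
Reagents that add atoms: Lawesson's reagent COc1ccc(cc1)P1(=S)SP(=S)(S1)c1ccc(OC)cc1
Why: Thionation of a secondary amide with Lawesson's reagent through a thiaoxaphosphetane (addition then cycloreversion), selective for the amide C=O because the sulfone, the SEM acetal and the C–Br bond do not react.

Step 7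
Reactants: 13 5-bromo-N-[(4-methylbenzenesulfonyl)methyl]-1-SEM-1H-pyrrole-2-carbothioamide
Product: 14 methyl 5-bromo-N-[(4-methylbenzenesulfonyl)methyl]-1-SEM-1H-pyrrole-2-carbimidothioate
Conditions: MeI, K2CO3, acetone, 0 °C to rt
Reagents that add atoms: iodomethane CI
Why: S-alkylation of a thioamide (thioimidate formation), in which the soft sulfur of the thioamidate is methylated much faster than nitrogen and the mild base at low temperature leaves the base-sensitive N–CH2–SO2 unit intact.

Step 8
Reactants: 4 6-bromo-4-methoxy-1-SEM-1H-indole-3-carbaldehyde; 14 methyl 5-bromo-N-[(4-methylbenzenesulfonyl)methyl]-1-SEM-1H-pyrrole-2-carbimidothioate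
Product: 17 5-(6-bromo-4-methoxy-1-SEM-1H-indol-3-yl)-2-(5-bromo-1-SEM-1H-pyrrol-2-yl)-1,3-oxazole, via alkoxide adduct 15 (not isolated), via tosyl dihydrooxazole 16 (not isolated)
Conditions: KOtBu (2.5 equiv), THF, −20 °C to rt; then MeOH, 55 °C
Reagents that add atoms: none
Why: The methylene of 14, acidified by the sulfonyl group on one side and the C=N nitrogen on the other, is deprotonated by KOtBu, and the resulting 2-azaallyl-type carbanion attacks the formyl carbon of 4, forming the C4–C5 bond and alkoxide 15. The alkoxide oxygen then adds to the thioimidate carbon and methanethiolate departs, forming the O1–C2 bond and 4-tosyl-4,5-dihydrooxazole 16; by Baldwin's classification the ring closes in a 5-endo-trig sense, which is no obstacle here because oxygen adds to a C=N carbon that carries its own leaving group and the double bond is regenerated at once (equivalently, an anionic [3+2] addition of the azaallyl anion across C=O followed by loss of thiolate). Warming with methoxide then removes p-toluenesulfinate from C4 together with the C5 hydrogen, a 1,2-elimination driven by formation of the aromatic oxazole. The closest known reaction type is the van Leusen oxazole synthesis in its variant with N-(tosylmethyl)imino compounds, which turns aldehydes into 2-substituted oxazoles. The two sp3 centres created in 15 and 16 form without control and both are destroyed on aromatisation, so no stereocontrol is required. Only the regiochemistry has to be right, and it cannot go wrong: the nucleophilic carbon of 14 necessarily ends as C4 (bearing H), the formyl carbon as C5 (bearing the indole) and the imidate carbon as C2 (bearing the pyrrole), while the SEM groups keep the N–H sites from consuming base and the small formyl electrophile stays accessible beside the C4 methoxy group.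

Step 9
Reactants: 17 5-(6-bromo-4-methoxy-1-SEM-1H-indol-3-yl)-2-(5-bromo-1-SEM-1H-pyrrol-2-yl)-1,3-oxazole
Product: 18 5-(6-bromo-4-methoxy-1H-indol-3-yl)-2-(5-bromo-1H-pyrrol-2-yl)-1,3-oxazole
Conditions: Bu4NF (1 M in THF), H2NCH2CH2NH2, THF, 65 °C
Reagents that add atoms: none
Why: Fluoride-induced SEM cleavage, in which fluoride attacks silicon and the β-silyl ether fragments to ethene and an N-CH2-O hemiaminal anion that loses formaldehyde (scavenged by ethylenediamine), so both N–H groups should be freed at once without touching the aryl bromides, the methyl ether or the oxazole.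

Compound list
1 | 6-bromo-4-methoxy-1H-indole | COc1cc(Br)cc2[nH]ccc12 | starting material
2 | N-[(6-bromo-4-methoxy-1H-indol-3-yl)methylidene]-N-methylmethanaminium chloride (C3 iminium chloride, not isolated) | COc1cc(Br)cc2[nH]cc(C=[N+](C)C)c12.[Cl-] | intermediate
3 | 6-bromo-4-methoxy-1H-indole-3-carbaldehyde | COc1cc(Br)cc2[nH]cc(C=O)c12 | intermediate
4 | 6-bromo-4-methoxy-1-{[2-(trimethylsilyl)ethoxy]methyl}-1H-indole-3-carbaldehyde | COc1cc(Br)cc2n(COCC[Si](C)(C)C)cc(C=O)c12 | intermediate
5 | 5-bromo-1H-pyrrole-2-carboxylic acid | OC(=O)c1ccc(Br)[nH]1 | starting material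
6 | (5-bromo-1H-pyrrol-2-yl)(1H-imidazol-1-yl)methanone (acyl imidazolide, not isolated) | O=C(c1ccc(Br)[nH]1)n1ccnc1 | intermediate
7 | 5-bromo-1H-pyrrole-2-carboxamide | NC(=O)c1ccc(Br)[nH]1 | intermediate
8 | 5-bromo-1-{[2-(trimethylsilyl)ethoxy]methyl}-1H-pyrrole-2-carboxamide | NC(=O)c1ccc(Br)n1COCC[Si](C)(C)C | intermediate
9 | formaldehyde | C=O | starting material
10 | sodium p-toluenesulfinate | Cc1ccc(cc1)S(=O)[O-].[Na+] | starting material
11 | 5-bromo-N-(hydroxymethyl)-1-SEM-1H-pyrrole-2-carboxamide (not isolated) | OCNC(=O)c1ccc(Br)n1COCC[Si](C)(C)C | intermediate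
12 | 5-bromo-N-[(4-methylbenzenesulfonyl)methyl]-1-SEM-1H-pyrrole-2-carboxamide | Cc1ccc(cc1)S(=O)(=O)CNC(=O)c1ccc(Br)n1COCC[Si](C)(C)C | intermediate
13 | 5-bromo-N-[(4-methylbenzenesulfonyl)methyl]-1-SEM-1H-pyrrole-2-carbothioamide | Cc1ccc(cc1)S(=O)(=O)CNC(=S)c1ccc(Br)n1COCC[Si](C)(C)C | intermediate
14 | methyl 5-bromo-N-[(4-methylbenzenesulfonyl)methyl]-1-SEM-1H-pyrrole-2-carbimidothioate (drawn E; C=N geometry labile) | CS/C(=N/CS(=O)(=O)c1ccc(C)cc1)c1ccc(Br)n1COCC[Si](C)(C)C | intermediate
15 | potassium 1-(6-bromo-4-methoxy-1-SEM-indol-3-yl)-2-{[(5-bromo-1-SEM-pyrrol-2-yl)(methylsulfanyl)methylidene]amino}-2-tosylethan-1-olate (not isolated; two uncontrolled sp3 centres, racemic diastereomer mixture, both erased later) | COc1cc(Br)cc2n(COCC[Si](C)(C)C)cc(C([O-])C(N=C(SC)c3ccc(Br)n3COCC[Si](C)(C)C)S(=O)(=O)c3ccc(C)cc3)c12.[K+] | intermediate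
16 | 5-(6-bromo-4-methoxy-1-SEM-indol-3-yl)-2-(5-bromo-1-SEM-pyrrol-2-yl)-4-tosyl-4,5-dihydro-1,3-oxazole (not isolated; racemic, C4/C5 configuration uncontrolled and erased on aromatisation) | COc1cc(Br)cc2n(COCC[Si](C)(C)C)cc(C3OC(=NC3S(=O)(=O)c3ccc(C)cc3)c3ccc(Br)n3COCC[Si](C)(C)C)c12 | intermediate
17 | 5-(6-bromo-4-methoxy-1-SEM-1H-indol-3-yl)-2-(5-bromo-1-SEM-1H-pyrrol-2-yl)-1,3-oxazole | COc1cc(Br)cc2n(COCC[Si](C)(C)C)cc(-c3cnc(-c4ccc(Br)n4COCC[Si](C)(C)C)o3)c12 | intermediate
18 | 5-(6-bromo-4-methoxy-1H-indol-3-yl)-2-(5-bromo-1H-pyrrol-2-yl)-1,3-oxazole | COc1cc(Br)cc2[nH]cc(-c3cnc(-c4ccc(Br)[nH]4)o3)c12 | target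

Total step count: 9 (steps 1–2 for the indole partner, steps 3–7 for the pyrrole partner, steps 8–9 after convergence).
Longest linear sequence: 7 steps (steps 3 to 9).

Steps most likely to fail

1. Step 8. The addition to the electron-rich, peri-substituted formyl group may be reversible, and displacement of thiolate at the donor-substituted imidate carbon may be slow. The carbanion could then decay by loss of sulfinate before the ring closes, and the final elimination could stall at the dihydrooxazole stage. Fallback (Robinson–Gabriel construction of the same ring with the same atom assignment, without protecting groups): setting out from aldehyde 3 and acid 5, the aldehyde is condensed with TosMIC (K2CO3, MeOH, reflux) to give 5-(6-bromo-4-methoxy-1H-indol-3-yl)-1,3-oxazole F1, used only as a masked aminomethyl ketone. Hydrolytic ring opening of this C2-unsubstituted oxazole (conc. aq. HCl, MeOH, reflux) should give 2-amino-1-(6-bromo-4-methoxy-1H-indol-3-yl)ethan-1-one hydrochloride F2. Coupling with acid 5 (EDC·HCl, HOBt, iPr2NEt, DMF) gives 5-bromo-N-[2-(6-bromo-4-methoxy-1H-indol-3-yl)-2-oxoethyl]-1H-pyrrole-2-carboxamide F3. Cyclodehydration (POCl3, 80 °C, or PPh3/I2/Et3N in CH2Cl2) closes the oxazole and comes back to the route at target 18.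

2. Step 5. In warm aqueous acid the SEM N,O-acetal may be lost, the pyrrole ring may be attacked at C3 or C4 by formaldehyde or the N-acyliminium ion, and the weakly nucleophilic amide may condense only slowly. Fallback (amidoalkylation without acid): setting out from amide 8, hydroxymethylation with aqueous formaldehyde under K2CO3 catalysis (EtOH/H2O, rt) gives 11, this time isolated. Acetylation (Ac2O, pyridine) gives ({5-bromo-1-SEM-1H-pyrrole-2-carbonyl}amino)methyl acetate F4. Sodium p-toluenesulfinate 10 in DMF at rt then replaces acetate through the transient N-acylimine and comes back to the route at 12.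

3. Step 9. Cleavage of two SEM groups from electron-rich heteroaromatic nitrogens may be incomplete or may stop at N-hydroxymethyl species, and prolonged heating with fluoride may erode the bromopyrrole. Fallback (acidolysis, then base-mediated loss of formaldehyde): setting out from 17, TFA in CH2Cl2 (0 °C to rt) cleaves the silylethyl ether to give [6-bromo-3-{2-[5-bromo-1-(hydroxymethyl)pyrrol-2-yl]-1,3-oxazol-5-yl}-4-methoxyindol-1-yl]methanol F5. K2CO3 in MeOH/H2O at rt then expels formaldehyde from both hemiaminals and comes back to the route at 18.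

Further compounds
F1 | step 8 | 5-(6-bromo-4-methoxy-1H-indol-3-yl)-1,3-oxazole | COc1cc(Br)cc2[nH]cc(-c3cnco3)c12
F2 | step 8 | 2-amino-1-(6-bromo-4-methoxy-1H-indol-3-yl)ethan-1-one hydrochloride | COc1cc(Br)cc2[nH]cc(C(=O)CN)c12.Cl
F3 | step 8 | 5-bromo-N-[2-(6-bromo-4-methoxy-1H-indol-3-yl)-2-oxoethyl]-1H-pyrrole-2-carboxamide | COc1cc(Br)cc2[nH]cc(C(=O)CNC(=O)c3ccc(Br)[nH]3)c12
F4 | step 5 | ({5-bromo-1-SEM-1H-pyrrole-2-carbonyl}amino)methyl acetate | CC(=O)OCNC(=O)c1ccc(Br)n1COCC[Si](C)(C)C
F5 | step 9 | [6-bromo-3-{2-[5-bromo-1-(hydroxymethyl)pyrrol-2-yl]-1,3-oxazol-5-yl}-4-methoxyindol-1-yl]methanol | COc1cc(Br)cc2n(CO)cc(-c3cnc(-c4ccc(Br)n4CO)o3)c12
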